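Partner cannot wait for a feed: its half-life by decay is 2.5 s, and in oak the starting material takes 20.0 s to arrive, while maple holds its whole charge from the first moment.

all flasks: partner 5.25 mM; protic impurity 1.00 mM; initiator 100 µM

| charge | starting material | time | remark |
|---|---|---|---|
| maple | 0.0050 M | 40 s | everything together in a closed stirred flask, run for 40 s |
| oak | 0.0050 M (fed, over 20.0 s) | 40 s | a stirred flask in which starting material is dosed at a steady rate over 20.0 s without added volume, worked up at 40 s |
| alder | 0.0050 M | 40 s | plug flow through a tube for 40 s, no back-mixing |
| larch | 0.0050 M |  | one stirred flow tank at steady state, fed with the mixture as stated, mean residence time 40 s |

    initiator → 2 initiating radical (k1 = 0.00668 /s)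
    starting material + initiating radical → capped initiator + first chain carrier (k2 = 9.61 × 10⁶ /M/s)
    partner + first chain carrier → target + second chain carrier (k3 = 2.70 × 10⁵ /M/s)
    starting material + second chain carrier → released group + first chain carrier (k4 = 5.21 × 10⁵ /M/s)
    2 second chain carrier → ended chains (k5 = 2.1 × 10⁶ /M/s)
    partner + target → over-reaction product (k6 = 2.50 /M/s)
    starting material + protic impurity → quenched substrate (k7 = 11.8 /M/s)
    partner → decomposed reagent (k8 = 0.280 /s)

- a step written with two of one species runs at k times the square of its concentration and takes two of it each time
- the stated concentrations are those of everything mixed, before any reaction; amounts are the same in each set-up
- the feed brings no volume worth counting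
- run time (maple): 40 s

* the set-up with the highest amount of target at the outlet or at the end, in percent of the starting material put in ("none" if the first two lie within 2 percentage points) (maple / oak / alder / larch / none)
* amount of target at the outlet or at the end, in percent of the starting material put in, maple
* amount of target at the outlet or at the end, in percent of the starting material put in, oak
* amount of target at the outlet or at the end, in percent of the starting material put in, alder
* amount of target at the outlet or at the end, in percent of the starting material put in, larch

Maple and oak look nearly the same, so we reckon them side by side. Carriers are born in pairs from initiator and die in pairs of second chain carrier. Where births balance deaths, with initiator held at its charge, that carrier sits at a balance level: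

c(second chain carrier) = root of (initiation constant × c(initiator) / termination constant) = 0.564 µM

Starting material then falls by the chain with a pseudo-first-order constant, and its inverse is the delay of the chain behind a feed:

chain constant = 0.294 /s, delay = 3.40 s

In maple the chain at that balance level starts at 1.47 mM/s, against 1.47 mM/s for partner decay. So about half of the partner should reach target, which is 52.5% of the starting material, a crude figure that lets both rates fall together.

In oak we let the chain, once it has caught up, run at the feed, 0.250 mM/s, which is less than partner decay at partner's charge. The chain constant lies close to the decay constant 0.280 /s, so the time T at which our reckoning brings oak's partner to zero stands on both sides of one equation, and we go round it: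

T = ln((c(partner) + h + feed × T) / h) / decay constant, with h = feed / decay constant = 0.893 mM

first round, T dropped on the right: 6.89 s

second round, that T put back: 7.77 s

T falls inside the dosing. T less the delay is 4.37 s, the working time: the seconds of feed that turn into target. Our figure for oak's target is then working time over dosing time, 21.8%. Larch we leave unreckoned.

The forecast says 62% for maple, 24% for oak, 62% for alder and 86% for larch, so larch, holding that “slow dosing starves the chain during the partner's short life”. It stands above our maple figure and above our oak figure.

The simulation gives 51.9% for maple, 21.8% for oak, 51.9% for alder and 86.8% for larch, so larch leads. Oak's target fraction times its dosing time reads as a working time of 4.36 s, beside our 4.37 s. The neighbour is oak with partner raised to 0.021 M, or 4.20 equiv. The same rounds give T as 11.4 s, then 11.9 s, so a working time of 8.46 s and target at 42.3%. That flask kept 0% of its partner and ended at 38.9% of target, with 48% of its starting material left.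

The rate constants are made up; the rest is arithmetic.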